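Monday's flask charges 2.17 free catalyst per added ligand, and two chemists read that ratio in different ways.

| flask | starting material | coupling partner | free catalyst | added ligand | remark | time |
|---|---|---|---|---|---|---|
| green | 0.25 M | 0.30 M | 2.5 mM | 1.4 mM | run made earlier |  |
| amber | 0.25 M | 0.30 M | 2.5 mM | 3.6 mM | run made earlier |  |
| violet | 0.25 M | 0.70 M | 2.5 mM | 2.3 mM | run made earlier |  |
| Sunday's | 0.25 M | 0.300 M | 2.5 mM | 2.3 mM |  | 15 min |
| Thursday's | 1.0 M | 0.300 M | 0.60 mM | 3.0 mM |  | 15 min |
| Saturday's | 0.25 M | 0.300 M | 2.5 mM | 1.2 mM |  | 15 min |
| Monday's | 0.40 M | 1.20 M | 5.0 mM | 2.3 mM |  | 15 min |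

- green (time / min: product / %, starting material / %): 0.833: 2, 99; 1.33: 4, 98; 2.50: 3, 92; 4.00: 8, 93; 6.00: 11, 86; 10.0: 17, 82
- amber (time / min: product / %, starting material / %): 2.00: 1, 98; 4.00: 6, 95; 5.00: 2, 92; 8.00: 6, 94; 10.0: 6, 95
- violet (time / min: product / %, starting material / %): 1.00: 4, 97; 2.50: 6, 95; 5.00: 11, 90; 8.00: 11, 88; 10.0: 14, 86

(scatter of a reading: 1.5 percentage points)

* the flasks by amount of product, in percent of the starting material charged, highest first, at 15 min (Sunday's / Thursday's / Saturday's / Monday's)
* the amount of product, in percent of the starting material charged of the flask you put first, at 15 min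
* the amount of product, in percent of the starting material charged of the flask you put last, at 15 min

The first chemist made the forecast. From the green and amber runs she reads inhibition by added ligand, suspects “an off-cycle catalyst–ligand complex”, and lets the rate go with free catalyst over added ligand. She orders the flasks Monday's > Saturday's > Sunday's > Thursday's, with 42% for Monday's and 3% for Thursday's.

The second chemist takes over her order but disputes Monday's number. He assumes that one added ligand holds one free catalyst, tightly. Where catalyst exceeds ligand, ligand is then the limiting reagent of the binding. So he counts differently: Monday's has 2.70 mM of spare catalyst, the charge of free catalyst minus the charge of added ligand.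

The green run has 1.10 mM of spare catalyst. Its reading of 17% of product at 10.0 min, taken as first order in starting material, gives a scattered constant of 0.0186 min⁻¹. Scaled by spare catalyst, with no correction for Monday's other charges, Monday's constant is 0.0457 min⁻¹. That gives 49.6% at 15 min, more than the forecast.

His number is partly a guess too, since no earlier run changes the catalyst charge. His rule also has a weak point. The violet run, with more coupling partner, reached 14% at 10.0 min on a spare of 0.200 mM. So he claims the rule for a clear excess of catalyst.

Monday's gives 47.8%, Thursday's gives 1.38%, and the order is Monday's > Saturday's > Sunday's > Thursday's.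

    starting material + free catalyst → catalyst intermediate A (k = 0.440 M⁻¹ s⁻¹)
    coupling partner + catalyst intermediate A ⇌ catalyst intermediate B (K = 7.60 M⁻¹, k = 0.460 M⁻¹ s⁻¹)
    catalyst intermediate B ⇌ by-product + catalyst intermediate C (K = 0.190 M, k = 0.970 s⁻¹)
    catalyst intermediate C → free catalyst + product (k = 0.550 s⁻¹)
    free catalyst + added ligand ⇌ idle complex (K = 13000 M⁻¹, k = 8.70 M⁻¹ s⁻¹)

At 15.0 min the idle complex holds 44.0% of Monday's catalyst, and Monday's added ligand stands at 4.41% of its own charge. The forecast's ratio view holds up in Sunday's flask, near equal charges: Sunday's gives 15.2% against its 14%, on a spare of 0.200 mM. Monday's flask charged instead with 0.013 M of free catalyst has a spare of 10.7 mM. The constant scaled to that spare gives 93.4%, and that flask gives 95.1%.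

The data are calculated for substances that don't exist, noise included.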